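**Retrosynthetic overview**

1. Locants of the trans-fused hydroazulene core: C1 = CH–O(anisoyl), C2=C3(Me), C4, C5, C6 = C(OH), C7 = CH(iPr), C8, C9 = C=O, C10 = C(Me). The five-membered ring is C6–C7–C8–C9–C10; the seven-membered ring is C1–C6 plus C10.
2. Late stage: C9 ketone by oxidation and C1 anisoate by acylation. The C1 carbinol comes from a hydroxyl-directed reduction of the C1 enone. The seven-membered ring is closed last, by an intramolecular carbonyl-ene reaction that forms C1–C2.
3. The cyclopentane is made by semipinacol ring contraction of a cyclohexane 2,3-epoxy silyl ether (ring C1, C10, C9, C8, C7, C6). C6 shifts from C1 to C10, C1 leaves the ring as a formyl group, and the epoxide oxygen stays on C9.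
4. Enabling feature: C10 is a quaternary carbon flanked by two oxygenated carbons (C1–O and C9=O), the aldol-type array that a semipinacol shift onto a trisubstituted epoxide delivers. Its methyl and the C7 isopropyl are 1,3 on the cyclopentane, hence 1,4 on a six-membered ring once C1 is put back between C10 and C6. That is the p-menthane pattern of carvone, whose carbonyl carbon becomes C1.
5. The epoxy silyl ether comes from (S)-carvone by hydrogenation, alpha-prime hydroxylation, Michael addition (sets C6), methylenation, directed reduction and directed epoxidation. Ring order: six-membered (chiral pool), then five-membered (ring contraction), then seven-membered (ene closure).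

Key step: step 10

Remark: the enolate hydroxylation of step 2 is assumed to give mainly the alcohol trans to isopropyl; this does not matter, because C6 is made planar again in step 4.

**Route**

Step 1
Reactants: 1 (S)-(+)-carvone
Product: 2 (S)-carvotanacetone
Conditions: H2 (1 atm), RhCl(PPh3)3 (cat.), benzene, rt
Reagents that add atoms: none
Why: Chemoselective homogeneous hydrogenation: RhCl(PPh3)3 should saturate the unhindered 1,1-disubstituted isopropenyl alkene and leave the trisubstituted conjugated ring alkene and the stereocenter untouched.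

Step 2
Reactants: 2 (S)-carvotanacetone
Product: 4 (5R,6R)-6-hydroxy-2-methyl-5-(propan-2-yl)cyclohex-2-en-1-one, via lithium dienolate 3 (not isolated)
Conditions: LiN(iPr)2, THF, −78 °C; 2-(benzenesulfonyl)-3-phenyloxaziridine, −78 °C; H2O
Reagents that add atoms: 2-(benzenesulfonyl)-3-phenyloxaziridine, O=S(=O)(c1ccccc1)N1OC1c1ccccc1
Why: Kinetic deprotonation at the alpha-prime carbon C6 followed by electrophilic enolate hydroxylation with the N-sulfonyloxaziridine should place oxygen on C6, anti to isopropyl; this configuration is erased again in step 4.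

Step 3
Reactants: 4 (5R,6R)-6-hydroxy-2-methyl-5-(propan-2-yl)cyclohex-2-en-1-one
Product: 5 (5R,6R)-6-[(2-methoxypropan-2-yl)oxy]-2-methyl-5-(propan-2-yl)cyclohex-2-en-1-one
Conditions: 2-methoxypropene, PPTS (cat.), CH2Cl2, 0 °C
Reagents that add atoms: 2-methoxypropene, COC(C)=C
Why: Acid-catalysed addition of the alcohol to the enol ether (mixed ketal formation) gives a base-stable ether that, unlike a silyl ether, cannot shift between the two oxygens of the enolate made in step 4.

Step 4
Reactants: 5 (5R,6R)-6-[(2-methoxypropan-2-yl)oxy]-2-methyl-5-(propan-2-yl)cyclohex-2-en-1-one; 6 but-3-en-2-one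
Product: 8 (5R,6S)-6-[(2-methoxypropan-2-yl)oxy]-2-methyl-6-(3-oxobutyl)-5-(propan-2-yl)cyclohex-2-en-1-one, via lithium enolate 7 (not isolated)
Conditions: LiN(iPr)2, THF, −78 °C; 6, −78 °C; AcOH quench at −78 °C
Reagents that add atoms: none
Why: Michael addition of the fully substituted alpha-alkoxy enolate to the vinyl ketone should occur on the enolate face anti to the neighbouring isopropyl group, so the chain ends trans and the C6 oxygen cis to isopropyl, which fixes the quaternary stereocenter C6.

Step 5
Reactants: 8 (5R,6S)-6-[(2-methoxypropan-2-yl)oxy]-2-methyl-6-(3-oxobutyl)-5-(propan-2-yl)cyclohex-2-en-1-one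
Product: 10 (5R,6S)-6-hydroxy-2-methyl-6-(3-methylbut-3-en-1-yl)-5-(propan-2-yl)cyclohex-2-en-1-one, via ketal-protected triene 9 (not isolated)
Conditions: Ph3PCH3Br, KOtBu, THF, 0 °C; then PPTS, MeOH, rt
Reagents that add atoms: methylenetriphenylphosphorane (from Ph3PCH3Br and KOtBu), C=P(c1ccccc1)(c1ccccc1)c1ccccc1
Why: Wittig methylenation should take the unhindered methyl ketone and not the conjugated ketone flanked by a quaternary carbon, and mild acid methanolysis then removes the mixed ketal without touching the alkenes.

Step 6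
Reactants: 10 (5R,6S)-6-hydroxy-2-methyl-6-(3-methylbut-3-en-1-yl)-5-(propan-2-yl)cyclohex-2-en-1-one
Product: 11 (1S,2S,6R)-3-methyl-1-(3-methylbut-3-en-1-yl)-6-(propan-2-yl)cyclohex-3-ene-1,2-diol
Conditions: Me4NBH(OAc)3, MeCN/AcOH, −30 °C
Reagents that add atoms: none
Why: Hydroxyl-directed reduction of the Evans–Saksena type: the C6 hydroxyl binds boron and delivers hydride to the C1 carbonyl on its own face, which should set C1 with its hydroxyl trans to the C6 hydroxyl; the enone is not reduced by this reagent without such delivery.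

Step 7
Reactants: 11 (1S,2S,6R)-3-methyl-1-(3-methylbut-3-en-1-yl)-6-(propan-2-yl)cyclohex-3-ene-1,2-diol
Product: 12 (1S,2S,6R)-2-[(tert-butyldimethylsilyl)oxy]-3-methyl-1-(3-methylbut-3-en-1-yl)-6-(propan-2-yl)cyclohex-3-en-1-ol
Conditions: TBSOTf (1.05 equiv), 2,6-lutidine, CH2Cl2, −78 °C
Reagents that add atoms: tert-butyldimethylsilyl trifluoromethanesulfonate, CC(C)(C)[Si](C)(C)OS(=O)(=O)C(F)(F)F
Why: Silyl ether formation at low temperature should select the secondary allylic C1 hydroxyl over the more hindered tertiary C6 hydroxyl.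

Step 8
Reactants: 12 (1S,2S,6R)-2-[(tert-butyldimethylsilyl)oxy]-3-methyl-1-(3-methylbut-3-en-1-yl)-6-(propan-2-yl)cyclohex-3-en-1-ol
Product: 13 C9,C10-epoxide of 12 (9R,10R; epoxide oxygen cis to the C6 hydroxyl and to isopropyl; trans to the C1 silyl ether)
Conditions: VO(acac)2 (cat.), t-BuOOH, toluene, 0 °C
Reagents that add atoms: tert-butyl hydroperoxide, CC(C)(C)OO
Why: Vanadium-catalysed hydroxyl-directed epoxidation: the homoallylic C6 hydroxyl (cyclohex-3-en-1-ol array) should deliver oxygen to the ring alkene on its own face, while the allylic silyl ether blocks the other face and the remote 1,1-disubstituted alkene is less nucleophilic and less well placed.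

Step 9
Reactants: 13 C9,C10-epoxide of 12
Product: 14 C6 trimethylsilyl ether of 13
Conditions: 1-(trimethylsilyl)imidazole, CH2Cl2, rt
Reagents that add atoms: 1-(trimethylsilyl)imidazole, C[Si](C)(C)n1ccnc1
Why: Neutral silyl transfer caps the hindered tertiary alcohol with a group that survives step 10 yet is more labile than the TBS ether, so that it can be removed selectively in step 13.

Step 10
Reactants: 14 C6 trimethylsilyl ether of 13
Product: 15 (1R,2S,3R,5R)-5-[(tert-butyldimethylsilyl)oxy]-1-methyl-2-(3-methylbut-3-en-1-yl)-3-(propan-2-yl)-2-[(trimethylsilyl)oxy]cyclopentane-1-carbaldehyde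
Conditions: TBSOTf (0.2 equiv), 2,6-di-tert-butyl-4-methylpyridine (0.3 equiv), CH2Cl2, −78 to −40 °C
Reagents that add atoms: none
Why: Silylation of the epoxide oxygen by TBSOTf triggers heterolysis of the tertiary C10–O bond while the ring bond C1–C6 shifts from C1 to C10 on the face opposite to the departing oxygen, pushed by the lone pair of the C1 silyl ether; the resulting silyloxocarbenium ion hands its silyl group to triflate, which closes the catalytic cycle and leaves the silyl group formally moved from the C1 oxygen to the C9 oxygen. The closest known reaction type is the semipinacol rearrangement of 2,3-epoxy alcohols and their silyl ethers under Lewis acids or silyl triflates (the non-aldol aldol process), in the ring-contracting variant known for 2,3-epoxycyclohexanols. The cyclopentane C6–C7–C8–C9–C10 is closed by a 1,2-alkyl shift through a three-centre bridged transition state, not by cyclisation of an open chain. C10 is the only new stereocenter and is set by inversion at the epoxide carbon, so the epoxide on the face of the C6 oxygen should give the formyl carbon on that face and the methyl on the opposite one; C6 migrates with retention and C9 keeps its C–O bond. The step needs C6 migration to win over the 1,2-hydride shift from C1 and over any shift from the C9 side: the trans relationship of the C1 silyloxy group and the epoxide puts the C1 hydrogen syn to the leaving oxygen, where it cannot reach the backside of C10, and leaves C1–C6 as the only bond that can, while the oxonium-bound C9 side is the poorer donor.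

Step 11
Reactants: 15 (1R,2S,3R,5R)-5-[(tert-butyldimethylsilyl)oxy]-1-methyl-2-(3-methylbut-3-en-1-yl)-3-(propan-2-yl)-2-[(trimethylsilyl)oxy]cyclopentane-1-carbaldehyde
Product: 16 C3-methylidene hydroazulen-1-ol (core locants: 1-OH as both epimers; 6-OTMS; 7-isopropyl; 9-OTBS; 10-methyl; 6S,7R,9R,10R)
Conditions: Me2AlCl (2 equiv), CH2Cl2, −78 to −20 °C; aq. Rochelle salt
Reagents that add atoms: none
Why: Intramolecular carbonyl-ene reaction of type 2 (enophile tethered to the central carbon of a 1,1-disubstituted alkene) promoted by Me2AlCl should close the seven-membered ring through the C1–C2 bond; the C1 configuration and the position of the new alkene (exocyclic or C3=C4) do not matter, because both are erased in step 12.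

Step 12
Reactants: 16 C3-methylidene hydroazulen-1-ol
Product: 18 hydroazulen-1-one with C2=C3 alkene (core locants: 3-methyl; 6-OTMS; 7-isopropyl; 9-OTBS; 10-methyl; 6S,7R,9R,10R), via exo-methylene ketone 17 (not isolated)
Conditions: Dess–Martin periodinane, NaHCO3, CH2Cl2, 0 °C to rt; then DBU, rt
Reagents that add atoms: none
Why: Dess–Martin oxidation followed by base-mediated isomerisation of the beta,gamma-unsaturated ketone into conjugation should give the endocyclic trisubstituted enone, the only conjugated isomer possible because C10 is quaternary.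

Step 13
Reactants: 18 hydroazulen-1-one with C2=C3 alkene
Product: 20 hydroazulene-1,6-diol (core locants: 1-OH cis to the C10 methyl; C2=C3; 9-OTBS; 1R,6S,7R,9R,10R), via hydroxy enone 19 (not isolated)
Conditions: PPTS, MeOH, 0 °C; evaporate; Me4NBH(OAc)3, MeCN/AcOH, −30 °C
Reagents that add atoms: none
Why: Mild methanolysis frees the tertiary C6 hydroxyl while the secondary TBS ether survives, and Evans–Saksena hydroxyl-directed 1,3-anti reduction then delivers hydride to the C1 ketone from the face of the C6 oxygen, which should set the C1 hydroxyl anti to the C6 hydroxyl and cis to the angular methyl.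

Step 14
Reactants: 20 hydroazulene-1,6-diol; 21 4-methoxybenzoyl chloride
Product: 22 C1 4-methoxybenzoate of 20 (1R,6S,7R,9R,10R)
Conditions: Et3N, DMAP (cat.), CH2Cl2, 0 °C to rt
Reagents that add atoms: none
Why: DMAP-catalysed acyl transfer should esterify the secondary allylic C1 alcohol only, the tertiary C6 alcohol being inert under these conditions.

Step 15
Reactants: 22 C1 4-methoxybenzoate of 20
Product: 23 C6,C9-diol anisoate (1R,6S,7R,9R,10S)
Conditions: HF·pyridine, pyridine/THF, 0 °C to rt
Reagents that add atoms: none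
Why: Fluoride-mediated desilylation under buffered conditions should free the C9 alcohol without cleaving the allylic ester.

Step 16
Reactants: 23 C6,C9-diol anisoate
Product: 24 target CNP0246512.2 (1R,6S,7R,10S)
Conditions: Dess–Martin periodinane, NaHCO3, CH2Cl2, 0 °C
Reagents that add atoms: none
Why: Dess–Martin oxidation takes the only secondary alcohol to the C9 ketone under neutral buffered conditions, which should avoid retro-aldol cleavage of the beta-hydroxy ketone and leave the tertiary alcohol and the ester untouched.

**Compound list**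

1 | (S)-(+)-carvone, (5S)-2-methyl-5-(prop-1-en-2-yl)cyclohex-2-en-1-one | CC1=CC[C@@H](CC1=O)C(C)=C | starting material
2 | (S)-carvotanacetone, (5S)-2-methyl-5-(propan-2-yl)cyclohex-2-en-1-one | CC1=CC[C@@H](CC1=O)C(C)C | intermediate
3 | lithium cross-conjugated dienolate of 2 (OLi on C1, C1=C6 and C10=C9 double bonds) | CC1=CC[C@H](C(C)C)C=C1O[Li] | intermediate (not isolated)
4 | (5R,6R)-6-hydroxy-2-methyl-5-(propan-2-yl)cyclohex-2-en-1-one (hydroxyl trans to isopropyl) | CC1=CC[C@H](C(C)C)[C@@H](O)C1=O | intermediate
5 | (5R,6R)-6-[(2-methoxypropan-2-yl)oxy]-2-methyl-5-(propan-2-yl)cyclohex-2-en-1-one | CC1=CC[C@H](C(C)C)[C@@H](OC(C)(C)OC)C1=O | intermediate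
6 | but-3-en-2-one | C=CC(C)=O | starting material
7 | lithium enolate of 5 (C1=C6 enolate, ketal oxygen on C6) | CC1=CC[C@H](C(C)C)C(OC(C)(C)OC)=C1O[Li] | intermediate (not isolated)
8 | (5R,6S)-6-[(2-methoxypropan-2-yl)oxy]-2-methyl-6-(3-oxobutyl)-5-(propan-2-yl)cyclohex-2-en-1-one (C6 oxygen cis, chain trans to isopropyl) | CC1=CC[C@H](C(C)C)[C@](CCC(C)=O)(OC(C)(C)OC)C1=O | intermediate
9 | (5R,6S)-6-[(2-methoxypropan-2-yl)oxy]-2-methyl-6-(3-methylbut-3-en-1-yl)-5-(propan-2-yl)cyclohex-2-en-1-one | CC1=CC[C@H](C(C)C)[C@](CCC(C)=C)(OC(C)(C)OC)C1=O | intermediate (not isolated)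
10 | (5R,6S)-6-hydroxy-2-methyl-6-(3-methylbut-3-en-1-yl)-5-(propan-2-yl)cyclohex-2-en-1-one | CC1=CC[C@H](C(C)C)[C@](CCC(C)=C)(O)C1=O | intermediate
11 | (1S,2S,6R)-3-methyl-1-(3-methylbut-3-en-1-yl)-6-(propan-2-yl)cyclohex-3-ene-1,2-diol (trans diol) | CC1=CC[C@H](C(C)C)[C@](CCC(C)=C)(O)[C@H]1O | intermediate
12 | (1S,2S,6R)-2-[(tert-butyldimethylsilyl)oxy]-3-methyl-1-(3-methylbut-3-en-1-yl)-6-(propan-2-yl)cyclohex-3-en-1-ol | CC1=CC[C@H](C(C)C)[C@](CCC(C)=C)(O)[C@H]1O[Si](C)(C)C(C)(C)C | intermediate
13 | C9,C10-epoxide of 12 (9R,10R; epoxide cis to the C6 hydroxyl and to isopropyl, trans to the C1 silyl ether) | C[C@@]12O[C@@H]1C[C@H](C(C)C)[C@](CCC(C)=C)(O)[C@H]2O[Si](C)(C)C(C)(C)C | intermediate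
14 | C6 trimethylsilyl ether of 13 | C[C@@]12O[C@@H]1C[C@H](C(C)C)[C@](CCC(C)=C)(O[Si](C)(C)C)[C@H]2O[Si](C)(C)C(C)(C)C | intermediate
15 | (1R,2S,3R,5R)-5-[(tert-butyldimethylsilyl)oxy]-1-methyl-2-(3-methylbut-3-en-1-yl)-3-(propan-2-yl)-2-[(trimethylsilyl)oxy]cyclopentane-1-carbaldehyde | O=C[C@]1(C)[C@H](O[Si](C)(C)C(C)(C)C)C[C@H](C(C)C)[C@]1(CCC(C)=C)O[Si](C)(C)C | intermediate
16 | C3-methylidene hydroazulen-1-ol (1-OH both epimers, 6-OTMS, 7-isopropyl, 9-OTBS, 10-methyl; 6S,7R,9R,10R) | OC1CC(=C)CC[C@]2(O[Si](C)(C)C)[C@@H](C(C)C)C[C@@H](O[Si](C)(C)C(C)(C)C)[C@@]12C | intermediate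
17 | C3-methylidene hydroazulen-1-one (6-OTMS, 9-OTBS; 6S,7R,9R,10R) | O=C1CC(=C)CC[C@]2(O[Si](C)(C)C)[C@@H](C(C)C)C[C@@H](O[Si](C)(C)C(C)(C)C)[C@@]12C | intermediate (not isolated)
18 | hydroazulen-1-one with C2=C3 alkene (3-methyl, 6-OTMS, 7-isopropyl, 9-OTBS, 10-methyl; 6S,7R,9R,10R) | O=C1C=C(C)CC[C@]2(O[Si](C)(C)C)[C@@H](C(C)C)C[C@@H](O[Si](C)(C)C(C)(C)C)[C@@]12C | intermediate
19 | 6-hydroxy hydroazulen-1-one (C2=C3, 9-OTBS; 6S,7R,9R,10R) | O=C1C=C(C)CC[C@]2(O)[C@@H](C(C)C)C[C@@H](O[Si](C)(C)C(C)(C)C)[C@@]12C | intermediate (not isolated)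
20 | hydroazulene-1,6-diol (C2=C3, 9-OTBS; 1R,6S,7R,9R,10R) | O[C@@H]1C=C(C)CC[C@]2(O)[C@@H](C(C)C)C[C@@H](O[Si](C)(C)C(C)(C)C)[C@@]12C | intermediate
21 | 4-methoxybenzoyl chloride | COc1ccc(cc1)C(=O)Cl | starting material
22 | C1 4-methoxybenzoate of 20 (1R,6S,7R,9R,10R) | COc1ccc(C(=O)O[C@@H]2C=C(C)CC[C@]3(O)[C@@H](C(C)C)C[C@@H](O[Si](C)(C)C(C)(C)C)[C@@]23C)cc1 | intermediate
23 | C6,C9-diol anisoate (1R,6S,7R,9R,10S) | COc1ccc(C(=O)O[C@@H]2C=C(C)CC[C@]3(O)[C@@H](C(C)C)C[C@@H](O)[C@@]23C)cc1 | intermediate
24 | CNP0246512.2 (1R,6S,7R,10S) | COc1ccc(C(=O)O[C@@H]2C=C(C)CC[C@]3(O)[C@@H](C(C)C)CC(=O)[C@@]23C)cc1 | target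

**Step count and risks**

Total step count: 16. Longest linear sequence: 16 steps from (S)-carvone.

Steps most likely to fail:

1. Step 10 (ring contraction). The shift of the oxygenated carbon C6 has to start from the less populated half-chair with isopropyl pseudo-axial. The process may instead divert to 1,2-hydride migration from C1, to Grob-type cleavage of the C1–C6 bond pushed by the C6 oxygen, or to a free cation with loss of the inversion at C10. The fallback sets out from 13, rejoins the route at 15, and replaces the 1,2-shift by cleavage and re-closure. Tetrabutylammonium fluoride in THF removes the silyl ether to give the epoxy diol F1. Pb(OAc)4 in benzene cleaves the C1–C6 glycol to the open-chain epoxy keto aldehyde F2. The trivalent titanium reagent Cp2TiCl (from Cp2TiCl2 and Zn dust, THF) opens the epoxide reductively at C10 to a titanium enolate, which closes the cyclopentane by intramolecular aldol addition to the C6 ketone and gives the dihydroxy aldehyde F3. C9 keeps its configuration; chelation of enolate and ketone oxygens should place the formyl group cis to the new hydroxyl and the chain anti to isopropyl. TBSCl and imidazole silylate the secondary C9 hydroxyl to give the hydroxy aldehyde F4, and 1-(trimethylsilyl)imidazole then caps the tertiary hydroxyl to give 15.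

2. Step 4 (C6 quaternary centre). The hindered alpha-alkoxy enolate may be quenched by proton transfer while the vinyl ketone oligomerises, or the product methyl ketone enolate may close onto the C1 ketone. The fallback sets out from 5 and rejoins at 10. The same enolate 7 is alkylated directly with 4-iodo-2-methylbut-1-ene in THF/DMPU, an SN2 alkylation in place of conjugate addition plus olefination. This gives 9 without the diketone 8, and the methanolysis of step 5 then gives 10.

3. Step 11 (seven-membered ring). The neopentyl aldehyde may resist the ene closure, or the Lewis acid may strip the tertiary trimethylsilyl ether and let the freed alcohol add to the activated alkene. The fallback sets out from 15 and rejoins at 18. CH2=CHMgBr adds to the aldehyde to give the vinyl carbinol F5 as both C1 epimers. Ring-closing metathesis with the second-generation Grubbs catalyst RuCl2(H2IMes)(PCy3)(=CHPh) joins the vinyl and isopropenyl groups to the cycloheptenol F6. Dess–Martin oxidation then gives 18.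

Further compounds
F1 | step 10 | epoxy diol (13 without the silyl group) | C[C@@]12O[C@@H]1C[C@H](C(C)C)[C@](CCC(C)=C)(O)[C@H]2O
F2 | step 10 | open-chain epoxy keto aldehyde (C1 formyl on the epoxide carbon C10, C6 ketone) | O=C[C@]1(C)O[C@@H]1C[C@H](C(C)C)C(=O)CCC(C)=C
F3 | step 10 | dihydroxy aldehyde (15 with free C6 and C9 hydroxyls) | O=C[C@]1(C)[C@H](O)C[C@H](C(C)C)[C@]1(CCC(C)=C)O
F4 | step 10 | hydroxy aldehyde (C9 TBS ether, free C6 hydroxyl) | O=C[C@]1(C)[C@H](O[Si](C)(C)C(C)(C)C)C[C@H](C(C)C)[C@]1(CCC(C)=C)O
F0 | step 4 | none | none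
F5 | step 11 | vinyl carbinol from 15 (both C1 epimers) | C=CC(O)[C@]1(C)[C@H](O[Si](C)(C)C(C)(C)C)C[C@H](C(C)C)[C@]1(CCC(C)=C)O[Si](C)(C)C
F6 | step 11 | cycloheptenol with C2=C3 alkene (1-OH both epimers, 6-OTMS, 9-OTBS) | OC1C=C(C)CC[C@]2(O[Si](C)(C)C)[C@@H](C(C)C)C[C@@H](O[Si](C)(C)C(C)(C)C)[C@@]12C
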